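**Retrosynthetic overview**
1. Target ⇐ global O-debenzylation of its tribenzyl ether ⇐ reagent-controlled syn hydroboration–oxidation of a 3-aryl-2H-chromene (sets C3 and C4 together, 3,4-trans) ⇐ reduction and dehydration of an isoflavone.
2. Isoflavone ⇐ 2'-fluorochalcone epoxide in one flask: a 1,2-shift of the ring-A aroyl group from C2 to C3 makes C3–C4, and the former epoxide oxygen O1 then closes onto C8a by SNAr. The C2–C4 bond of the chalcone is a temporary bond that the shift cleaves, so a 1,3-diaryl C3 chain becomes the 1,2-diaryl isoflavonoid chain, as in the biogenesis of the skeleton.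
3. Enabling feature: C3 is benzylic to ring B, whose O-2' and O-4' (ortho and para to C1') stabilise positive charge on C3 and trigger the shift; C4 sits on C4a, ortho to C8a of ring A, so at the ketone level it activates a C8a–F bond for closure of the pyran ring.
4. Chalcone epoxide ⇐ epoxidation and aldol condensation ⇐ ring-A methyl ketone (from 5-fluoro-2-methoxyphenol) + ring-B aldehyde (from 2,3-dimethoxy-1,4-benzoquinone).
5. Ring order: rings A and B are bought as benzene rings; the pyran ring C is the only ring formed (key step). Fluorine is lost in the key step, and the C4 ketone and C2=C3 bond are taken down in the two steps after it.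

Key step: step 7

Assumption: 2,3-dimethoxy-1,4-benzoquinone is taken as purchasable; where it is not stocked, one oxidation of commercial 2,3-dimethoxyphenol (Fremy's salt or salcomine/O2) supplies it without changing the route.

**Step 1**
Reactants: 1 5-fluoro-2-methoxyphenol
Product: 2 2-(benzyloxy)-4-fluoro-1-methoxybenzene
Conditions: BnBr, K2CO3, DMF, 60 °C
Reagents that add atoms: benzyl bromide, BrCc1ccccc1
Why: Williamson ether synthesis at the phenoxide oxygen; benzyl is chosen because it should survive every later step and leave under neutral hydrogenolysis at the end.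

**Step 2**
Reactants: 2 2-(benzyloxy)-4-fluoro-1-methoxybenzene
Product: 3 1-[4-(benzyloxy)-2-fluoro-5-methoxyphenyl]ethan-1-one
Conditions: Ac2O, In(OTf)3 (cat.), LiClO4, MeNO2, 50 °C
Reagents that add atoms: acetic anhydride, CC(=O)OC(C)=O
Why: Friedel–Crafts acylation: the only free position para to an oxygen donor is the one para to OBn and ortho to F (the position para to OMe carries F), so the acetyl group should enter there and place F ortho to the future C4 carbonyl.

**Step 3**
Reactants: 4 2,3-dimethoxy-1,4-benzoquinone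
Product: 6 1,4-bis(benzyloxy)-2,3-dimethoxybenzene, via 2,3-dimethoxyhydroquinone 5 (not isolated)
Conditions: Na2S2O4, KOH, n-Bu4NBr (cat.), BnBr, THF/H2O, rt → 50 °C, Ar
Reagents that add atoms: benzyl bromide, BrCc1ccccc1
Why: Dithionite reduces the quinone to the hydroquinone dianion, which is trapped in the same flask by Williamson O-benzylation under phase transfer, so the air-sensitive hydroquinone is never handled.

**Step 4**
Reactants: 6 1,4-bis(benzyloxy)-2,3-dimethoxybenzene
Product: 7 2,5-bis(benzyloxy)-3,4-dimethoxybenzaldehyde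
Conditions: POCl3, DMF, 75 °C; then H2O
Reagents that add atoms: N,N-dimethylformamide, CN(C)C=O; water, O
Why: Vilsmeier–Haack formylation of the electron-rich tetraalkoxybenzene; the two free ring positions are equivalent by symmetry, so a single aldehyde should form.

**Step 5**
Reactants: 3 1-[4-(benzyloxy)-2-fluoro-5-methoxyphenyl]ethan-1-one; 7 2,5-bis(benzyloxy)-3,4-dimethoxybenzaldehyde
Product: 8 (E)-1-[4-(benzyloxy)-2-fluoro-5-methoxyphenyl]-3-[2,5-bis(benzyloxy)-3,4-dimethoxyphenyl]prop-2-en-1-one
Conditions: KOH, EtOH/THF, 0 °C → rt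
Reagents that add atoms: none
Why: Claisen–Schmidt condensation (crossed aldol, then E1cB dehydration) between the methyl ketone and the non-enolisable aldehyde should give the conjugated (E)-enone as the thermodynamic product.

**Step 6**
Reactants: 8 (E)-chalcone
Product: 9 rac-trans-[3-(2,5-bis(benzyloxy)-3,4-dimethoxyphenyl)oxiran-2-yl][4-(benzyloxy)-2-fluoro-5-methoxyphenyl]methanone
Conditions: 30% H2O2, NaOH (aq.), MeOH/THF, 0 °C
Reagents that add atoms: hydrogen peroxide, OO
Why: Weitz–Scheffer nucleophilic epoxidation (conjugate addition of hydroperoxide, then closure of the enolate onto O–O) should give the trans epoxy ketone as a racemate, which suffices because both epoxide carbons become sp2 in step 7.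

**Step 7**
Reactants: 9 rac-trans-chalcone epoxide
Product: 11 7-(benzyloxy)-3-[2,5-bis(benzyloxy)-3,4-dimethoxyphenyl]-6-methoxy-4H-chromen-4-one, via formyl deoxybenzoin 10 (not isolated)
Conditions: BF3·OEt2 (0.3 equiv), CH2Cl2, −20 → 0 °C; then anhydrous K2CO3, DMF, CH2Cl2 distilled off, 80 °C
Reagents that add atoms: none
Why: BF3 binds the epoxide oxygen O1 and the C3–O1 bond ionises, because C3 is benzylic to ring B and the ether oxygens O-2' and O-4' carry the charge; the aroyl group then shifts from C2 to C3 (1,2-acyl shift of an α,β-epoxy ketone, a Meinwald-type rearrangement with close precedent on chalcone epoxides), which makes C3–C4, breaks the temporary C2–C4 bond and leaves O1 on C2 as the formyl/enol oxygen of 10. Added K2CO3 forms the enolate of this β-keto aldehyde, and its oxygen O1 displaces fluoride from C8a, which is ortho to the C4 ketone (intramolecular SNAr by addition–elimination; the closest known type is the cyclisation of 1-(2-fluoroaryl)-1,3-dicarbonyl enolates to chromones). Ring C closes in the 6-exo-trig mode (attack at C8a, with the C8a=C8 π bond outside the new ring) and becomes an aromatic 4-pyranone, which drives the step. No stereocentre is formed: C3 and C4 leave the step sp2 and are set together in step 9. The step needs acyl shift over hydride shift and O- over C-attack; the first is secured by the cation-stabilising ring B on C3 and the high migratory aptitude of acyl groups in epoxy ketones, the second by geometry, since only O1 reaches C8a through a six-membered transition state. Anhydrous carbonate in DMF is chosen to limit retro-Claisen loss of the formyl carbon.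

**Step 8**
Reactants: 11 tribenzyl isoflavone
Product: 13 7-(benzyloxy)-3-[2,5-bis(benzyloxy)-3,4-dimethoxyphenyl]-6-methoxy-2H-chromene, via isoflavan-4-ol 12 (not isolated)
Conditions: NaBH4, THF/EtOH, 0 °C → rt; then TsOH·H2O, toluene (THF/EtOH distilled off), 60 °C
Reagents that add atoms: none
Why: Borohydride should reduce the chromone first at C2 (conjugate addition) and then at the C4 ketone; acid then ionises the oxygen-stabilised benzylic C4–OH and removes H-3 (E1 dehydration) to give the conjugated 3-aryl-2H-chromene, so the stereochemistry of 12 is irrelevant.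

**Step 9**
Reactants: 13 3-aryl-2H-chromene
Product: 14 (3S,4R)-7-(benzyloxy)-3-[2,5-bis(benzyloxy)-3,4-dimethoxyphenyl]-6-methoxychroman-4-ol
Conditions: IpcBH2 [from (+)-α-pinene, made beforehand], THF, −25 → 0 °C; then NaOH, 30% H2O2, 0 °C → rt
Reagents that add atoms: hydrogen peroxide, OO
Why: Brown asymmetric hydroboration–oxidation: boron adds to the less substituted C4 and hydrogen to C3 on the same face, and oxidation with retention places OH cis to H-3, so aryl and OH are 3,4-trans; the face is chosen by the isopinocampheyl group on boron (reagent control), and by analogy with 1-arylcycloalkenes the (+)-α-pinene series should lead to (3S,4R) (the antipodal reagent serves if the sense proves opposite).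

**Step 10**
Reactants: 14 (3S,4R)-tribenzyl isoflavan-4-ol
Product: 15 (3S,4R)-3-(2,5-dihydroxy-3,4-dimethoxyphenyl)-6-methoxychromane-4,7-diol (CNP0163454.1)
Conditions: H2 (1 atm), 10% Pd/C, EtOAc/MeOH, rt; work-up under Ar
Reagents that add atoms: none
Why: Hydrogenolysis of the three aryl benzyl ethers on palladium under neutral conditions is expected to be faster than cleavage of the secondary benzylic C4–OH bond, and it avoids acid, which would ionise C4 and close the 2'-OH onto it.

**Compound list**
1 | 5-fluoro-2-methoxyphenol | COc1ccc(F)cc1O | starting material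
2 | 2-(benzyloxy)-4-fluoro-1-methoxybenzene | COc1ccc(F)cc1OCc1ccccc1 | intermediate
3 | 1-[4-(benzyloxy)-2-fluoro-5-methoxyphenyl]ethan-1-one | CC(=O)c1cc(OC)c(OCc2ccccc2)cc1F | intermediate
4 | 2,3-dimethoxy-1,4-benzoquinone | COC1=C(OC)C(=O)C=CC1=O | starting material
5 | 2,3-dimethoxyhydroquinone (not isolated) | COc1c(O)ccc(O)c1OC | intermediate
6 | 1,4-bis(benzyloxy)-2,3-dimethoxybenzene | COc1c(OCc2ccccc2)ccc(OCc2ccccc2)c1OC | intermediate
7 | 2,5-bis(benzyloxy)-3,4-dimethoxybenzaldehyde | O=Cc1cc(OCc2ccccc2)c(OC)c(OC)c1OCc1ccccc1 | intermediate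
8 | (E)-1-[4-(benzyloxy)-2-fluoro-5-methoxyphenyl]-3-[2,5-bis(benzyloxy)-3,4-dimethoxyphenyl]prop-2-en-1-one | COc1cc(C(=O)/C=C/c2cc(OCc3ccccc3)c(OC)c(OC)c2OCc2ccccc2)c(F)cc1OCc1ccccc1 | intermediate
9 | rac-trans-[3-(2,5-bis(benzyloxy)-3,4-dimethoxyphenyl)oxiran-2-yl][4-(benzyloxy)-2-fluoro-5-methoxyphenyl]methanone (racemate, one enantiomer drawn) | COc1cc(C(=O)[C@@H]2O[C@H]2c2cc(OCc3ccccc3)c(OC)c(OC)c2OCc2ccccc2)c(F)cc1OCc1ccccc1 | intermediate
10 | 3-[4-(benzyloxy)-2-fluoro-5-methoxyphenyl]-2-[2,5-bis(benzyloxy)-3,4-dimethoxyphenyl]-3-oxopropanal (α-formyl deoxybenzoin, racemic keto–enol mixture, not isolated) | COc1cc(C(=O)C(C=O)c2cc(OCc3ccccc3)c(OC)c(OC)c2OCc2ccccc2)c(F)cc1OCc1ccccc1 | intermediate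
11 | 7-(benzyloxy)-3-[2,5-bis(benzyloxy)-3,4-dimethoxyphenyl]-6-methoxy-4H-chromen-4-one | COc1cc2c(cc1OCc1ccccc1)occ(-c1cc(OCc3ccccc3)c(OC)c(OC)c1OCc1ccccc1)c2=O | intermediate
12 | 7-(benzyloxy)-3-[2,5-bis(benzyloxy)-3,4-dimethoxyphenyl]-6-methoxychroman-4-ol (racemic cis/trans mixture, not isolated) | COc1cc2c(cc1OCc1ccccc1)OCC(c1cc(OCc3ccccc3)c(OC)c(OC)c1OCc1ccccc1)C2O | intermediate
13 | 7-(benzyloxy)-3-[2,5-bis(benzyloxy)-3,4-dimethoxyphenyl]-6-methoxy-2H-chromene | COc1cc2c(cc1OCc1ccccc1)OCC(c1cc(OCc3ccccc3)c(OC)c(OC)c1OCc1ccccc1)=C2 | intermediate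
14 | (3S,4R)-7-(benzyloxy)-3-[2,5-bis(benzyloxy)-3,4-dimethoxyphenyl]-6-methoxychroman-4-ol (3,4-trans) | COc1cc2c(cc1OCc1ccccc1)OC[C@H](c1cc(OCc3ccccc3)c(OC)c(OC)c1OCc1ccccc1)[C@H]2O | intermediate
15 | (3S,4R)-3-(2,5-dihydroxy-3,4-dimethoxyphenyl)-6-methoxychromane-4,7-diol (3,4-trans) | COc1cc2c(cc1O)OC[C@H](c1cc(O)c(OC)c(OC)c1O)[C@H]2O | target

**Totals and risks**
Total step count: 10. Longest linear sequence: 8 steps (1 → 2 → 3 → 8 → 9 → 11 → 13 → 14 → 15; the branch from 4 is equally long).

The three steps most likely to fail: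

Step 7. The Lewis-acid opening may run into hydride shift or cleavage of the ortho benzyl ether instead of the acyl shift, and the β-keto aldehyde may lose its formyl carbon by retro-Claisen cleavage before the slow substitution at the electron-rich fluoroarene. The fallback sets out from chalcone 8: thallium(III) nitrate in MeOH/HC(OMe)3 brings about the oxidative 1,2-shift of ring B from the β- to the α-carbon (the classical chalcone-to-isoflavone rearrangement) and should give the isolable β-keto acetal 1-[4-(benzyloxy)-2-fluoro-5-methoxyphenyl]-2-[2,5-bis(benzyloxy)-3,4-dimethoxyphenyl]-3,3-dimethoxypropan-1-one F1. In it the formyl group is masked and no Lewis acid meets the benzyl ethers. After purification the acetal is unmasked with aqueous HCl in THF and closed at once with Cs2CO3 in DMSO, which returns to the route at isoflavone 11.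

Step 9. Facial discrimination by IpcBH2 may be poor on a hindered, ortho-substituted 3-aryl-2H-chromene, or the hydroboration may be slow. The fallback sets out from isoflavone 11: Noyori–Ikariya transfer hydrogenation with dynamic kinetic resolution [RuCl(p-cymene)((S,S)-TsDPEN), HCO2H/Et3N] should give the cis-alcohol (3S,4S)-7-(benzyloxy)-3-[2,5-bis(benzyloxy)-3,4-dimethoxyphenyl]-6-methoxychroman-4-ol F2, with C3 fixed by the catalyst. Mitsunobu inversion at C4 (4-nitrobenzoic acid, PPh3, DIAD; attack anti to the 3-aryl group) should give the (3S,4R)-4-nitrobenzoate F3, and methanolysis (K2CO3, MeOH) returns to the route at trans-alcohol 14.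

Step 10. The benzylic C4–O bond may be hydrogenolysed along with the benzyl ethers, or the freed hydroquinone may be oxidised on the catalyst. The fallback exchanges benzyl for silyl before the benzylic alcohol exists and sets out from isoflavone 11: hydrogenolysis (H2, Pd/C; the chromone is inert) should give 7-hydroxy-3-(2,5-dihydroxy-3,4-dimethoxyphenyl)-6-methoxy-4H-chromen-4-one F4, and silylation (TBSOTf, 2,6-lutidine) its tris-TBS ether F5. The conditions of step 8 should then give the tris-TBS 3-aryl-2H-chromene F6, and those of step 9 (oxidation with buffered H2O2) the tris-TBS (3S,4R)-chroman-4-ol F7. Fluoride (TBAF/AcOH, THF, 0 °C) then returns to the route at target 15.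

**Further compounds**
F1 | step 7 | 1-[4-(benzyloxy)-2-fluoro-5-methoxyphenyl]-2-[2,5-bis(benzyloxy)-3,4-dimethoxyphenyl]-3,3-dimethoxypropan-1-one (racemic) | COc1cc(C(=O)C(C(OC)OC)c2cc(OCc3ccccc3)c(OC)c(OC)c2OCc2ccccc2)c(F)cc1OCc1ccccc1
F2 | step 9 | (3S,4S)-7-(benzyloxy)-3-[2,5-bis(benzyloxy)-3,4-dimethoxyphenyl]-6-methoxychroman-4-ol (3,4-cis) | COc1cc2c(cc1OCc1ccccc1)OC[C@H](c1cc(OCc3ccccc3)c(OC)c(OC)c1OCc1ccccc1)[C@@H]2O
F3 | step 9 | (3S,4R)-7-(benzyloxy)-3-[2,5-bis(benzyloxy)-3,4-dimethoxyphenyl]-6-methoxychroman-4-yl 4-nitrobenzoate | COc1cc2c(cc1OCc1ccccc1)OC[C@H](c1cc(OCc3ccccc3)c(OC)c(OC)c1OCc1ccccc1)[C@H]2OC(=O)c1ccc([N+](=O)[O-])cc1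
F4 | step 10 | 7-hydroxy-3-(2,5-dihydroxy-3,4-dimethoxyphenyl)-6-methoxy-4H-chromen-4-one | COc1cc2c(cc1O)occ(-c1cc(O)c(OC)c(OC)c1O)c2=O
F5 | step 10 | 7-(tert-butyldimethylsilyloxy)-3-[2,5-bis(tert-butyldimethylsilyloxy)-3,4-dimethoxyphenyl]-6-methoxy-4H-chromen-4-one | COc1cc2c(cc1O[Si](C)(C)C(C)(C)C)occ(-c1cc(O[Si](C)(C)C(C)(C)C)c(OC)c(OC)c1O[Si](C)(C)C(C)(C)C)c2=O
F6 | step 10 | 7-(tert-butyldimethylsilyloxy)-3-[2,5-bis(tert-butyldimethylsilyloxy)-3,4-dimethoxyphenyl]-6-methoxy-2H-chromene | COc1cc2c(cc1O[Si](C)(C)C(C)(C)C)OCC(c1cc(O[Si](C)(C)C(C)(C)C)c(OC)c(OC)c1O[Si](C)(C)C(C)(C)C)=C2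
F7 | step 10 | (3S,4R)-7-(tert-butyldimethylsilyloxy)-3-[2,5-bis(tert-butyldimethylsilyloxy)-3,4-dimethoxyphenyl]-6-methoxychroman-4-ol | COc1cc2c(cc1O[Si](C)(C)C(C)(C)C)OC[C@H](c1cc(O[Si](C)(C)C(C)(C)C)c(OC)c(OC)c1O[Si](C)(C)C(C)(C)C)[C@H]2O
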